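## Retrosynthetic overview

1. The target comes from its 4‑O‑silyl ether, which is split at C7=C8 by a Z‑selective Horner–Wadsworth–Emmons reaction between a ring β‑ketophosphonate (C8) and a (4R)‑4‑silyloxy enal (C1–C7); this sets the 7Z,5E diene.
2. The ring β‑ketophosphonate comes from a 2‑(phosphonomethyl)‑3‑bromo‑5‑(octadienyl)furan: singlet oxygen breaks the furan to a cis‑enedione, and a chiral Brønsted acid closes C8–C12 and sets C12.
3. The furan precursor comes from furan: 2,5‑dibromination, halogen dance with hydroxymethylation, Br–Li exchange and alkylation with (2Z,5Z)‑1‑bromoocta‑2,5‑diene, then Michaelis–Becker phosphonylation.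
4. The enal comes from a silyl ynone by Noyori transfer hydrogenation (sets C4), silylation, semihydrogenation and cross‑metathesis.
5. Ring order: the furan is carried as a latent ring; the cyclopentenone is the only ring of the target and is formed in the key step.

Assumption: the sense of induction of the chiral acid in step 13 cannot be predicted with certainty; the route is written with the (R)‑acid, and its enantiomer is used if it gives the (S)‑carbinol.

## Route

Step 1
Reactants: 1 furan
Product: 2 2,5-dibromofuran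
Conditions: NBS (2.05 equiv), DMF, 0 °C to rt, dark
Reagents that add atoms: N-bromosuccinimide, O=C1CCC(=O)N1Br
Why: Electrophilic aromatic substitution of the electron-rich furan takes place at both alpha positions, so two equivalents of NBS give the 2,5-dibromide.

Step 2
Reactants: 2 2,5-dibromofuran
Product: 4 (3,5-dibromofuran-2-yl)methanol, via aryllithium 3 (not isolated)
Conditions: LiN(i-Pr)2 (1.1 equiv), THF, –78 °C, 1 h; (CH2O)n, –78 °C to rt; aq NH4Cl
Reagents that add atoms: formaldehyde (from paraformaldehyde), C=O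
Why: Halogen dance: the amide removes H-3 next to bromine and intermolecular bromine transfer moves lithium to the more stable alpha position flanked by bromine (as known for 2,5-dibromothiophene and 2-bromo-5-methylfuran), and the aryllithium then adds to formaldehyde.

Step 3
Reactants: 5 1-bromopent-2-yne; 6 prop-2-yn-1-ol
Product: 7 octa-2,5-diyn-1-ol
Conditions: CuI, NaI, K2CO3, DMF, rt, 16 h
Reagents that add atoms: none
Why: Copper-mediated propargylic alkynylation: the copper acetylide of 6 displaces the primary propargylic halide in an SN2 sense to give the skipped diyne.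

Step 4
Reactants: 7 octa-2,5-diyn-1-ol
Product: 8 (2Z,5Z)-octa-2,5-dien-1-ol
Conditions: H2 (1 atm), Pd/CaCO3 poisoned with Pb(OAc)2 (Lindlar catalyst), quinoline, MeOH, rt
Reagents that add atoms: none
Why: Lindlar semihydrogenation adds hydrogen syn to each alkyne and stops at the alkene, which sets both Z double bonds.

Step 5
Reactants: 8 (2Z,5Z)-octa-2,5-dien-1-ol
Product: 9 (2Z,5Z)-1-bromoocta-2,5-diene
Conditions: CBr4, PPh3, CH2Cl2, 0 °C
Reagents that add atoms: carbon tetrabromide, BrC(Br)(Br)Br
Why: Appel reaction: the alkoxyphosphonium ion is displaced by bromide at the primary carbon under neutral conditions, without allylic shift or loss of alkene geometry.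

Step 6
Reactants: 4 (3,5-dibromofuran-2-yl)methanol; 9 (2Z,5Z)-1-bromoocta-2,5-diene
Product: 11 {3-bromo-5-[(2Z,5Z)-octa-2,5-dien-1-yl]furan-2-yl}methanol, via lithiated alkoxide 10 (not isolated)
Conditions: NaH, THF, 0 °C; n-BuLi (1.05 equiv), –78 °C; then 9, –78 to 0 °C; aq NH4Cl
Reagents that add atoms: none
Why: After O-deprotonation, bromine–lithium exchange is much faster at the alpha bromide (C-5) than at the beta bromide (C-3), and the 2-furyllithium is alkylated by the primary allylic bromide in an SN2 reaction that leaves both Z alkenes and the ring bromine in place.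

Step 7
Reactants: 11 {3-bromo-5-[(2Z,5Z)-octa-2,5-dien-1-yl]furan-2-yl}methanol
Product: 13 diphenyl ({3-bromo-5-[(2Z,5Z)-octa-2,5-dien-1-yl]furan-2-yl}methyl)phosphonate, via furfuryl bromide 12 (not isolated)
Conditions: PBr3 (0.4 equiv), pyridine (cat.), Et2O, –20 °C; then NaP(O)(OPh)2 [from (PhO)2P(O)H and NaN(SiMe3)2], THF, –78 to 0 °C
Reagents that add atoms: diphenyl phosphite, O=[PH](Oc1ccccc1)Oc1ccccc1
Why: PBr3 turns the furfuryl alcohol into the reactive bromide, which is displaced at carbon by sodium diphenyl phosphite (Michaelis–Becker reaction) to give an Ando-type diaryl phosphonate.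

Step 8
Reactants: 14 methyl 4-chloro-4-oxobutanoate; 15 bis(trimethylsilyl)acetylene
Product: 16 methyl 4-oxo-6-(trimethylsilyl)hex-5-ynoate
Conditions: AlCl3, CH2Cl2, 0 °C
Reagents that add atoms: none
Why: Friedel–Crafts-type acylation: the acylium ion attacks the silylalkyne, and loss of one silyl group from the beta-silyl cation gives the silyl ynone.

Step 9
Reactants: 16 methyl 4-oxo-6-(trimethylsilyl)hex-5-ynoate
Product: 17 methyl (4R)-4-hydroxy-6-(trimethylsilyl)hex-5-ynoate
Conditions: RuCl[(R,R)-TsDPEN](p-cymene) (1 mol%), KOH (2 mol%), i-PrOH, rt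
Reagents that add atoms: none
Why: Noyori asymmetric transfer hydrogenation: the alkyne takes the place of the aryl group in the six-membered transition state, so the (R,R) catalyst delivers hydride to the face that gives the (R) propargylic alcohol (C4 of the target).

Step 10
Reactants: 17 methyl (4R)-4-hydroxy-6-(trimethylsilyl)hex-5-ynoate
Product: 19 methyl (4R)-4-[(tert-butyldimethylsilyl)oxy]hex-5-ynoate, via bis-silyl ether 18 (not isolated)
Conditions: TBSCl, imidazole, DMF, rt; then K2CO3 (0.3 equiv), MeOH, 0 °C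
Reagents that add atoms: tert-butyl(chloro)dimethylsilane, CC(C)(C)[Si](C)(C)Cl
Why: O-silylation blocks lactonisation of the gamma-hydroxy ester, and methoxide then cleaves only the alkynyl C–Si bond (protodesilylation), with no bond to the stereocentre broken.

Step 11
Reactants: 19 methyl (4R)-4-[(tert-butyldimethylsilyl)oxy]hex-5-ynoate
Product: 20 methyl (4R)-4-[(tert-butyldimethylsilyl)oxy]hex-5-enoate
Conditions: H2 (1 atm), Pd/CaCO3 poisoned with Pb(OAc)2 (Lindlar catalyst), quinoline, hexane, rt
Reagents that add atoms: none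
Why: Lindlar semihydrogenation reduces the terminal alkyne to the terminal alkene and stops there.

Step 12
Reactants: 20 methyl (4R)-4-[(tert-butyldimethylsilyl)oxy]hex-5-enoate; 21 (E)-but-2-enal
Product: 22 methyl (4R,5E)-4-[(tert-butyldimethylsilyl)oxy]-7-oxohept-5-enoate
Conditions: second-generation Hoveyda–Grubbs catalyst [RuCl2(H2IMes)(=CH-C6H4-2-O-i-Pr)] (3 mol%), CH2Cl2, 40 °C
Reagents that add atoms: none
Why: Olefin cross-metathesis of the terminal alkene with excess crotonaldehyde is driven by loss of propene and gives the conjugated E enal.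

Step 13
Reactants: 13 diphenyl ({3-bromo-5-[(2Z,5Z)-octa-2,5-dien-1-yl]furan-2-yl}methyl)phosphonate
Product: 25 diphenyl {(5R)-3-bromo-5-hydroxy-5-[(2Z,5Z)-octa-2,5-dien-1-yl]-2-oxocyclopent-3-en-1-yl}phosphonate, via endoperoxide 23 (not isolated), via cis-enedione 24 (not isolated)
Conditions: O2, tetraphenylporphyrin (0.2 mol%), 530 nm light, CH2Cl2, –78 °C; Me2S (2 equiv), –78 to –30 °C; then (R)-3,3'-bis(2,4,6-triisopropylphenyl)-1,1'-binaphthyl-2,2'-diyl N-triflylphosphoramide (5 mol%), toluene, –30 to 0 °C
Reagents that add atoms: dioxygen, O=O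
Why: Proposed new method: singlet oxygen adds [4+2] across the furan (the aromaticity-breaking event, far faster than the ene reaction of Z-disubstituted alkenes), Me2S reduces the endoperoxide to the cis-enedione, and the chiral acid protonates the C12 ketone of the β-ketophosphonate enol to give the 1,4-dihydroxypentadienyl cation of a Piancatelli rearrangement, whose conrotatory 4π closure (C8 to C12) inside the chiral ion pair favours one sense of rotation and so the (R) carbinol (the phosphonate makes C8 the only enolising position and its own stereocentre is removed in step 14); the closest known reactions are the chiral-phosphoric-acid-catalysed asymmetric aza-Piancatelli rearrangement, N-triflylphosphoramide-catalysed asymmetric Nazarov cyclisations and the cyclisation of furan-derived cis-enediones to 4-hydroxycyclopentenones.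

Step 14
Reactants: 25 diphenyl {(5R)-3-bromo-5-hydroxy-5-[(2Z,5Z)-octa-2,5-dien-1-yl]-2-oxocyclopent-3-en-1-yl}phosphonate; 22 methyl (4R,5E)-4-[(tert-butyldimethylsilyl)oxy]-7-oxohept-5-enoate
Product: 26 methyl (4R,5E,7Z,12R,14Z,17Z)-10-bromo-4-[(tert-butyldimethylsilyl)oxy]-12-hydroxy-9-oxoprosta-5,7,10,14,17-pentaen-1-oate
Conditions: NaI, DBU (1.05 equiv), THF, –78 to –20 °C
Reagents that add atoms: none
Why: Ando-type Z-selective Horner–Wadsworth–Emmons reaction: with aryloxy groups on phosphorus the kinetic adduct collapses faster than it reverts, so the aldehyde substituent ends cis to the acyl group (C9), which is the 7Z geometry, while the E enal alkene and C4 are untouched and, with one equivalent of amidine base, the tertiary hydroxyl stays protonated so that retro-aldol opening is not triggered.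

Step 15
Reactants: 26 methyl (4R,5E,7Z,12R,14Z,17Z)-10-bromo-4-[(tert-butyldimethylsilyl)oxy]-12-hydroxy-9-oxoprosta-5,7,10,14,17-pentaen-1-oate
Product: 27 methyl (4R,5E,7Z,12R,14Z,17Z)-10-bromo-4,12-dihydroxy-9-oxoprosta-5,7,10,14,17-pentaen-1-oate
Conditions: HF·pyridine, pyridine, THF, 0 °C to rt
Reagents that add atoms: none
Why: Fluoride-mediated desilylation under buffered, non-basic conditions frees the C4 hydroxyl without lactonisation, without ionising the tertiary allylic alcohol and without touching either stereocentre or the dienone geometry.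

## Compound list

1 | furan | c1ccoc1 | starting material
2 | 2,5-dibromofuran | Brc1ccc(Br)o1 | intermediate
3 | (3,5-dibromofuran-2-yl)lithium | [Li]c1oc(Br)cc1Br | intermediate
4 | (3,5-dibromofuran-2-yl)methanol | OCc1oc(Br)cc1Br | intermediate
5 | 1-bromopent-2-yne | CCC#CCBr | starting material
6 | prop-2-yn-1-ol | OCC#C | starting material
7 | octa-2,5-diyn-1-ol | CCC#CCC#CCO | intermediate
8 | (2Z,5Z)-octa-2,5-dien-1-ol | CC/C=C\C/C=C\CO | intermediate
9 | (2Z,5Z)-1-bromoocta-2,5-diene | CC/C=C\C/C=C\CBr | intermediate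
10 | sodium (3-bromo-5-lithiofuran-2-yl)methanolate | [Li]c1cc(Br)c(CO[Na])o1 | intermediate
11 | {3-bromo-5-[(2Z,5Z)-octa-2,5-dien-1-yl]furan-2-yl}methanol | CC/C=C\C/C=C\Cc1cc(Br)c(CO)o1 | intermediate
12 | 3-bromo-2-(bromomethyl)-5-[(2Z,5Z)-octa-2,5-dien-1-yl]furan | CC/C=C\C/C=C\Cc1cc(Br)c(CBr)o1 | intermediate
13 | diphenyl ({3-bromo-5-[(2Z,5Z)-octa-2,5-dien-1-yl]furan-2-yl}methyl)phosphonate | CC/C=C\C/C=C\Cc1cc(Br)c(CP(=O)(Oc2ccccc2)Oc2ccccc2)o1 | intermediate
14 | methyl 4-chloro-4-oxobutanoate | COC(=O)CCC(Cl)=O | starting material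
15 | bis(trimethylsilyl)acetylene | C[Si](C)(C)C#C[Si](C)(C)C | starting material
16 | methyl 4-oxo-6-(trimethylsilyl)hex-5-ynoate | COC(=O)CCC(=O)C#C[Si](C)(C)C | intermediate
17 | methyl (4R)-4-hydroxy-6-(trimethylsilyl)hex-5-ynoate | C[Si](C)(C)C#C[C@H](O)CCC(=O)OC | intermediate
18 | methyl (4R)-4-[(tert-butyldimethylsilyl)oxy]-6-(trimethylsilyl)hex-5-ynoate | C[Si](C)(C)C#C[C@H](O[Si](C)(C)C(C)(C)C)CCC(=O)OC | intermediate
19 | methyl (4R)-4-[(tert-butyldimethylsilyl)oxy]hex-5-ynoate | C#C[C@H](O[Si](C)(C)C(C)(C)C)CCC(=O)OC | intermediate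
20 | methyl (4R)-4-[(tert-butyldimethylsilyl)oxy]hex-5-enoate | C=C[C@H](O[Si](C)(C)C(C)(C)C)CCC(=O)OC | intermediate
21 | (E)-but-2-enal | C/C=C/C=O | starting material
22 | methyl (4R,5E)-4-[(tert-butyldimethylsilyl)oxy]-7-oxohept-5-enoate | O=C/C=C/[C@H](O[Si](C)(C)C(C)(C)C)CCC(=O)OC | intermediate
23 | diphenyl ({6-bromo-4-[(2Z,5Z)-octa-2,5-dien-1-yl]-2,3,7-trioxabicyclo[2.2.1]hept-5-en-1-yl}methyl)phosphonate (racemic) | CC/C=C\C/C=C\CC12OOC(CP(=O)(Oc3ccccc3)Oc3ccccc3)(O1)C(Br)=C2 | intermediate
24 | diphenyl [(3E,7Z,10Z)-3-bromo-2,5-dioxotrideca-3,7,10-trien-1-yl]phosphonate (the two carbonyl groups cis on C3=C4) | CC/C=C\C/C=C\CC(=O)/C=C(Br)\C(=O)CP(=O)(Oc1ccccc1)Oc1ccccc1 | intermediate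
25 | diphenyl {(5R)-3-bromo-5-hydroxy-5-[(2Z,5Z)-octa-2,5-dien-1-yl]-2-oxocyclopent-3-en-1-yl}phosphonate (C-1 epimers, labile) | CC/C=C\C/C=C\C[C@@]1(O)C=C(Br)C(=O)C1P(=O)(Oc1ccccc1)Oc1ccccc1 | intermediate
26 | methyl (4R,5E,7Z,12R,14Z,17Z)-10-bromo-4-[(tert-butyldimethylsilyl)oxy]-12-hydroxy-9-oxoprosta-5,7,10,14,17-pentaen-1-oate | CC/C=C\C/C=C\C[C@@]1(O)C=C(Br)C(=O)/C1=C\C=C\[C@H](O[Si](C)(C)C(C)(C)C)CCC(=O)OC | intermediate
27 | methyl (4R,5E,7Z,12R,14Z,17Z)-10-bromo-4,12-dihydroxy-9-oxoprosta-5,7,10,14,17-pentaen-1-oate (CNP0168693.2) | CC/C=C\C/C=C\C[C@@]1(O)C=C(Br)C(=O)/C1=C\C=C\[C@H](O)CCC(=O)OC | target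

## Step count and risks

Total step count: 15. Longest linear sequence: 8 steps (steps 3, 4, 5, 6, 7, 13, 14, 15).

The three steps most likely to fail:

Step 13. The enantioselective ring closure is new on this substrate, and a racemic background closure or Z-to-E isomerisation of the enedione could compete. The fallback sets out from 13 and comes back at 26. The photooxygenation and Me2S reduction are run as written (through 23 and 24), but the ring is closed with Et3N in CH2Cl2 at 0 °C, which gives racemic diphenyl {3-bromo-5-hydroxy-5-[(2Z,5Z)-octa-2,5-dien-1-yl]-2-oxocyclopent-3-en-1-yl}phosphonate F1. Olefination of F1 with the enantiopure aldehyde 22 under the conditions of step 14 gives 26 together with its C12 epimer, methyl (4R,5E,7Z,12S,14Z,17Z)-10-bromo-4-[(tert-butyldimethylsilyl)oxy]-12-hydroxy-9-oxoprosta-5,7,10,14,17-pentaen-1-oate F2. These two are diastereomers and are separated by preparative HPLC, so C12 is secured by separation and not by catalyst control.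

Step 14. The olefination takes place at a hindered cyclic ketophosphonate carbon next to a free tertiary alcohol, so the 7E isomer or ring opening could compete. The fallback sets out from 25 and comes back at 26. Whatever 7E isomer forms, methyl (4R,5E,7E,12R,14Z,17Z)-10-bromo-4-[(tert-butyldimethylsilyl)oxy]-12-hydroxy-9-oxoprosta-5,7,10,14,17-pentaen-1-oate F3, is separated and irradiated at 405 nm with thioxanthen-9-one (5 mol%) in degassed MeCN. This gives a photostationary mixture of the 7E and 7Z dienones, from which 26 is isolated and F3 is recycled, so the geometry is corrected by photoisomerisation and not by kinetic control.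

Step 2. The halogen dance has not been shown on 2,5-dibromofuran itself, and ring opening of the 3-lithiofuran could compete. The fallback sets out from 2 and comes back at 11. Mono bromine–lithium exchange of 2 (n-BuLi, 1 equiv, Et2O, –78 °C) gives (5-bromofuran-2-yl)lithium F4, which is alkylated with 9 to 2-bromo-5-[(2Z,5Z)-octa-2,5-dien-1-yl]furan F5. LiN(i-Pr)2 in THF at –78 °C then runs the halogen dance on this 2-bromo-5-alkylfuran, the substrate class for which the dance is established, to give {3-bromo-5-[(2Z,5Z)-octa-2,5-dien-1-yl]furan-2-yl}lithium F6, which is trapped with formaldehyde to give 11. The order of chain attachment and dance is inverted, so neither the dance on the dibromide nor the selective exchange of step 6 is needed.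

## Further compounds

F1 | step 13 | diphenyl {3-bromo-5-hydroxy-5-[(2Z,5Z)-octa-2,5-dien-1-yl]-2-oxocyclopent-3-en-1-yl}phosphonate (racemic) | CC/C=C\C/C=C\CC1(O)C=C(Br)C(=O)C1P(=O)(Oc1ccccc1)Oc1ccccc1
F2 | step 13 | methyl (4R,5E,7Z,12S,14Z,17Z)-10-bromo-4-[(tert-butyldimethylsilyl)oxy]-12-hydroxy-9-oxoprosta-5,7,10,14,17-pentaen-1-oate | CC/C=C\C/C=C\C[C@]1(O)C=C(Br)C(=O)/C1=C\C=C\[C@H](O[Si](C)(C)C(C)(C)C)CCC(=O)OC
F3 | step 14 | methyl (4R,5E,7E,12R,14Z,17Z)-10-bromo-4-[(tert-butyldimethylsilyl)oxy]-12-hydroxy-9-oxoprosta-5,7,10,14,17-pentaen-1-oate | CC/C=C\C/C=C\C[C@@]1(O)C=C(Br)C(=O)/C1=C/C=C/[C@H](O[Si](C)(C)C(C)(C)C)CCC(=O)OC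
F4 | step 2 | (5-bromofuran-2-yl)lithium | [Li]c1ccc(Br)o1
F5 | step 2 | 2-bromo-5-[(2Z,5Z)-octa-2,5-dien-1-yl]furan | CC/C=C\C/C=C\Cc1ccc(Br)o1
F6 | step 2 | {3-bromo-5-[(2Z,5Z)-octa-2,5-dien-1-yl]furan-2-yl}lithium | CC/C=C\C/C=C\Cc1cc(Br)c([Li])o1
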